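A process chemist brings you the autumn flask. Initiator starts a chain in which starting material and coupling partner give target. She asks what stands at 40 min and which remedy pays.

| flask | starting material | coupling partner | initiator | temperature | remark | time |
|---|---|---|---|---|---|---|
| autumn | 5 mM | 25 mM | 0.50 mM | 50 °C | the very flask that is asked about, followed so far |  |
| dawn | 10 mM | 25 mM | 0.50 mM | 50 °C | run made earlier |  |
| flask | 5.0 mM | 25.0 mM | 0.50 mM | 50 °C |  | 40 min |

autumn run (percent of the starting material charged)

| time / min | target / % | starting material / % |
|---|---|---|
| 2.50 | 41.3 | 8.3 |
| 6.00 | 43.5 | 7.1 |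
| 15.0 | 44.0 | 3.7 |
| 30.0 | 42.5 | 6.6 |

dawn run (percent of the starting material charged)

| time / s | target / % | starting material / % |
|---|---|---|
| 10.0 | 4.8 | 86.9 |
| 20.0 | 11.2 | 83.9 |
| 50.0 | 17.4 | 66.8 |

(readings scatter by 1 percentage point)

- Tuesday's: at 40 min take out 90 % of the released group then present, then wait 80 min
- Sunday's: at 40 min raise the temperature by 20 K, then wait 80 min
- Wednesday's: change nothing and wait 80 min more
- Thursday's: at 40 min add coupling partner, 50.0 % of the amount charged, then wait 80 min

- a species is counted by the starting material in it: one ended chains A counts as two
- the volume of additions can be left aside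
- steps that have been proposed: starting material + initiating radical -> capped initiator + first chain carrier; coupling partner -> decomposed reagent; initiator -> 2 initiating radical; coupling partner + first chain carrier <-> target + second chain carrier; 2 first chain carrier -> ended chains A; 2 second chain carrier -> ended chains B; starting material + second chain carrier -> released group + first chain carrier; target <-> isomer of the product
- the earlier runs do not show what temperature does; that part of a forecast is a guess

- target, in percent of the starting material first charged, at 40 min
- the remedy with the largest gain of target, or "none" below 2 percentage points (Tuesday's / Sunday's / Wednesday's / Thursday's / none)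
- target present, in percent of the starting material first charged, after Tuesday's
- target present, in percent of the starting material first charged, after Thursday's

Trust the readings first and watch two amounts. From 6.00 min to 30.0 min, autumn target averages 43.3 %. Over the same autumn readings, [starting material] shows no trend, and 94.2 % of the charge has gone. Their ratio, 0.460, is the share: target made per starting material consumed, the selectivity. The dawn run, with twice the [starting material], reads 0.524 at 50.0 s. That is a little higher, but each reading there carries 1 percentage point, so I carry the share across charges with caution.

The end state is then share times amount consumed. Autumn shows no further consumption, so I commit to 43.3 % at 40 min, and I expect the same after waiting. Turning the whole leftover at this share is worth 2.7 points, against a margin of 2 points, but the autumn readings show no restart, so I also commit to 43.3 % after Tuesday's and after Thursday's. A gain beyond that leftover needs a larger share. Temperature is the untested setting, so my guess is Sunday's.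

The forecast says 43 % (41 % to 44.5 %), 43 % after Tuesday's, 43.5 % after Thursday's, and best none: “Heating is a guess and offers no new initiator”.

The flask gives 43.2 %, with 43.2 % after Tuesday's and 43.2 % after Thursday's. Sunday's is best, gaining 12 points. At 40.0 min, starting material in this flask stands at 5.31 %, so the share reckons 43.6 % for it. Sunday's ends at 55.4 %, more than the 46.0 % that full conversion at the old share yields, so the share itself moved.

    starting material + initiating radical → capped initiator + first chain carrier (k = 5.70 × 10⁵ M⁻¹ s⁻¹, Ea = 29.0 kJ mol⁻¹)
    coupling partner → decomposed reagent (k = 0.00170 s⁻¹, Ea = 94.0 kJ mol⁻¹)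
    initiator → 2 initiating radical (k = 0.0270 s⁻¹, Ea = 93.0 kJ mol⁻¹)
    coupling partner + first chain carrier ⇌ target + second chain carrier (K = 0.0240, k = 1500 M⁻¹ s⁻¹, Ea = 41.0 kJ mol⁻¹, ΔH = −56.0 kJ mol⁻¹)
    2 first chain carrier → ended chains A (k = 3.00 × 10⁶ M⁻¹ s⁻¹, Ea = 26.0 kJ mol⁻¹)
    2 second chain carrier → ended chains B (k = 5.00 × 10⁶ M⁻¹ s⁻¹, Ea = 11.0 kJ mol⁻¹)
    starting material + second chain carrier → released group + first chain carrier (k = 2.50 × 10⁵ M⁻¹ s⁻¹, Ea = 34.0 kJ mol⁻¹)
    target ⇌ isomer of the product (K = 0.730, k = 0.0310 s⁻¹, Ea = 83.0 kJ mol⁻¹, ΔH = −34.0 kJ mol⁻¹)
    (constants at 50 °C)

Now take the neighbour charged with 8.5 mM of starting material. At 40.0 min it keeps 37 % unreacted, so the share gives 29.0 % of target. The computed neighbour holds 29.8 % of target.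

The data stem from a simulated flask on assumed constants, noise included.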